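(Readings and results come from a simulation for substances that don't exist.)

The moment of reading is 50% conversion, not a clock time, so the quick number asked for rests on what stands in the flask at that moment.

| flask | starting material | second substrate | enzyme | remark |
|---|---|---|---|---|
| west | 0.0067 M | 1.2 equiv | 0.044 mol% | run made earlier |
| east | 0.015 M | 1.2 equiv | 0.044 mol% | run made earlier |
| north | 0.010 M | 1.2 equiv | 0.066 mol% | run made earlier |
| flask | 0.010 M | 1.20 equiv | 0.044 mol% |  |

| west: time / min | west: target / % | east: time / min | east: target / % | north: time / min | north: target / % |
|---|---|---|---|---|---|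
| 0.200 | 19.7 | 0.500 | 70.5 | 0.200 | 41.0 |
| 0.333 | 28.6 | 1.00 | 89.9 | 0.667 | 75.6 |
| 0.667 | 45.1 | 1.33 | 95.9 | 1.00 | 86.1 |
| 1.33 | 67.0 | 2.00 | 98.8 | 1.50 | 94.3 |
| 2.50 | 85.1 | 2.50 | 99.9 | 2.50 | 98.3 |

(readings scatter by 0.5 percentage points)



1. factor on the rate of making target when 50% of the starting material are converted if second substrate is charged twice over
2. factor on the rate when 50% of the starting material are converted if enzyme is charged at 0.4 mol% instead

All 3 runs carry 1.2 equiv of second substrate, so none of them varies its ratio to the starting material. A neutral case serves as the zero of the scale: the starting material is the limiting reagent, one second substrate is spent per target, and the rate is taken in proportion to the second substrate left. At 50% conversion the flask has 0.00700 M left, and with the charge doubled it has 0.0190 M. Their ratio, 2.71, is the pool factor, the second substrate left after a change of charge over the second substrate left before it, at the same conversion. This reckoning commits to 2.71 for the doubling and, with the rate in proportion to enzyme, to 9.09 for the enzyme.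

The forecast starts from the same ratio of second substrate but takes an order of “about 0.3–0.5 in second substrate, though this is poorly resolved”. It gives 1.5 for the doubling and 9.5 for the enzyme.

The flask gives 2.59 for the doubling and 19.6 for the enzyme.

    second substrate ⇌ dormant form (K = 6.60, k = 1.30 s⁻¹)
    second substrate + starting complex ⇌ ternary complex (K = 45.0 M⁻¹, k = 1.40 × 10⁵ M⁻¹ s⁻¹)
    ternary complex → enzyme + target (k = 1800 s⁻¹)
    starting material + enzyme ⇌ starting complex (K = 290 M⁻¹, k = 3.50 × 10⁵ M⁻¹ s⁻¹)

The doubling lands beside the pool factor of 2.71, while the enzyme factor stands above the proportional 9.09. After 0.300 min the flask holds 0.00708 M of dormant form against 9.79 × 10⁻⁴ M of free second substrate, and the relaxation half-life between the two by that step alone, both ways together, is 0.463 s. Counted the same way at a conversion of 0.7, the second substrate left in this flask, both forms together, is 0.714 of its amount at 50% conversion, and the rate is 0.57 of its value there.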